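**Retrosynthetic overview**
1. Target 25 ⇐ tri-O-benzyl ether 24 (BCl3 debenzylation); the pyranone ring of the chromone is closed last, by one-carbon annulation of the 2-hydroxyaryl ketone in 1,4-diketone 22.
2. The 1,4-diketone ⇐ γ-lactone 15 + aryllithium 19 (then oxidation); the lactone ⇐ aldehyde ester 10 + aryllithium 13.
3. Aldehyde ester 10 ⇐ alkene cleavage of γ,δ-unsaturated ester 8, whose stereocentre comes by Johnson–Claisen chirality transfer from allylic alcohol (R)-6.
4. (R)-6 ⇐ ketoreductase reduction of achiral enone 5 ⇐ 4,4'-dihydroxybenzophenone 1 (benzylation, two Wittig homologations).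
5. Ring order: all benzene rings are bought; a temporary γ-lactone ring (step 9) is reopened (step 12); the 4H-pyran-4-one ring is formed last (step 15).

Assumption: the SMILES is read as the (R)-enantiomer (CIP order aroyl > chromen-3-yl > diarylmethyl > H); 13, 14 and 19 are written as monomeric lithium species.

**Step 1**
Reactants: 1 4,4'-dihydroxybenzophenone
Product: 2 bis[4-(benzyloxy)phenyl]methanone
Conditions: BnBr (2.3 equiv), K2CO3 (3 equiv), DMF, 60 °C
Reagents that add atoms: benzyl bromide, BrCc1ccccc1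
Why: Williamson etherification of both phenols gives benzyl ethers that survive ylides, aryllithiums and oxidants and can be removed at the end without base.

**Step 2**
Reactants: 2 bis[4-(benzyloxy)phenyl]methanone
Product: 3 1,1'-(2-methoxyethene-1,1-diyl)bis[4-(benzyloxy)benzene]
Conditions: Ph3P(CH2OMe)Cl (1.6 equiv), KOtBu (1.5 equiv), THF, 0 °C → 50 °C
Reagents that add atoms: (methoxymethyl)triphenylphosphonium chloride, [Cl-].COC[P+](c1ccccc1)(c1ccccc1)c1ccccc1
Why: Wittig olefination with the non-stabilised methoxymethylidene ylide turns the diaryl ketone into an enol ether, a masked one-carbon-homologated aldehyde.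

**Step 3**
Reactants: 3 1,1'-(2-methoxyethene-1,1-diyl)bis[4-(benzyloxy)benzene]
Product: 4 2,2-bis[4-(benzyloxy)phenyl]acetaldehyde
Conditions: HCl (2 M aq.), THF, 40 °C, under N2; used directly
Reagents that add atoms: water, O
Why: Acid-catalysed enol ether hydrolysis (protonation at the diaryl carbon, collapse of the hemiacetal) unmasks the diarylacetaldehyde while benzyl ethers are untouched.

**Step 4**
Reactants: 4 2,2-bis[4-(benzyloxy)phenyl]acetaldehyde
Product: 5 (3E)-5,5-bis[4-(benzyloxy)phenyl]pent-3-en-2-one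
Conditions: Ph3P=CHC(O)CH3 (1.3 equiv), toluene, 70 °C
Reagents that add atoms: 1-(triphenylphosphoranylidene)propan-2-one, CC(=O)C=P(c1ccccc1)(c1ccccc1)c1ccccc1
Why: Wittig olefination with the stabilised acetonyl ylide is (E)-selective and too weakly basic to enolise the aldehyde or deconjugate the enone.

**Step 5**
Reactants: 5 (3E)-5,5-bis[4-(benzyloxy)phenyl]pent-3-en-2-one
Product: 6 (2R,3E)-5,5-bis[4-(benzyloxy)phenyl]pent-3-en-2-ol
Conditions: ketoreductase ((R)-selective, NADPH-dependent, Lactobacillus kefir alcohol dehydrogenase type), NADP+ (cat.), i-PrOH (15% v/v), MgCl2 (1 mM), KH2PO4/K2HPO4 buffer pH 7.0, DMSO (10% v/v), 30 °C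
Reagents that add atoms: none
Why: Enzymatic asymmetric ketone reduction: the ketoreductase delivers hydride from NADPH (recycled by i-PrOH) to the Si face of the methyl ketone, telling the small methyl from the large alkenyl group, so the first stereocentre is set catalytically as (R) and the C=C is not reduced.

**Step 6**
Reactants: 6 (2R,3E)-5,5-bis[4-(benzyloxy)phenyl]pent-3-en-2-ol
Product: 8 ethyl (3R,4E)-3-{bis[4-(benzyloxy)phenyl]methyl}hex-4-enoate, via ketene acetal 7 (not isolated)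
Conditions: CH3C(OEt)3 (6 equiv), EtCO2H (10 mol%), xylenes, 140 °C, EtOH distilled off
Reagents that add atoms: triethyl orthoacetate, CCOC(C)(OCC)OCC
Why: Johnson–Claisen rearrangement: the mixed ketene acetal undergoes a suprafacial [3,3] shift through a chair with the carbinol methyl equatorial, which transfers the (R)-carbinol chirality to the new diarylmethyl-bearing C3 stereocentre (R) and gives the (E)-alkene.

**Step 7**
Reactants: 8 ethyl (3R,4E)-3-{bis[4-(benzyloxy)phenyl]methyl}hex-4-enoate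
Product: 10 ethyl (3S)-3-{bis[4-(benzyloxy)phenyl]methyl}-4-oxobutanoate, via diol 9 (not isolated)
Conditions: OsO4 (2 mol%), NaIO4 (4 equiv), 2,6-lutidine (2 equiv), 1,4-dioxane/H2O 3:1, rt; used directly
Reagents that add atoms: osmium tetroxide, O=[Os](=O)(=O)=O (oxygen donor, regenerated by sodium periodate, [Na+].[O-][I](=O)(=O)=O)
Why: Lemieux–Johnson oxidation (osmylation, then periodate glycol cleavage) cuts the propenyl group to the aldehyde under lutidine-buffered conditions that neither epimerise the α-stereocentre nor attack the electron-rich arenes (the descriptor changes to S only through CIP priorities).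

**Step 8**
Reactants: 11 2-bromo-5-methoxyphenol
Product: 12 1-bromo-4-methoxy-2-(methoxymethoxy)benzene
Conditions: MOMCl (1.5 equiv), i-Pr2NEt (2 equiv), CH2Cl2, 0 °C → rt
Reagents that add atoms: chloromethyl methyl ether, COCCl
Why: Williamson-type O-alkylation gives an acetal-protected aryl bromide suited to bromine–lithium exchange, the MOM group later being very acid-labile because it sits ortho to a carbonyl.

**Step 9**
Reactants: 10 ethyl (3S)-3-{bis[4-(benzyloxy)phenyl]methyl}-4-oxobutanoate; 12 1-bromo-4-methoxy-2-(methoxymethoxy)benzene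
Product: 15 (4S)-4-{bis[4-(benzyloxy)phenyl]methyl}-5-[4-methoxy-2-(methoxymethoxy)phenyl]oxolan-2-one (both C5 epimers), via aryllithium 13 (not isolated), via lithium alkoxide 14 (not isolated)
Conditions: 12 (1.15 equiv), n-BuLi (1.1 equiv), THF, −78 °C; then 10, −78 °C → rt; aq. NH4Cl
Reagents that add atoms: none
Why: Bromine–lithium exchange followed by 1,2-addition of the aryllithium to the aldehyde at −78 °C outruns enolisation and ester attack, and the γ-alkoxide lactonises (acyl substitution) so the stereocentre rests at a non-acidic position, the new carbinol centre being a mixture that is oxidised away in step 13.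

**Step 10**
Reactants: 16 4-bromobenzene-1,3-diol
Product: 17 5-(benzyloxy)-2-bromophenol
Conditions: BnBr (1.0 equiv), K2CO3 (1.1 equiv), acetone, rt; chromatography
Reagents that add atoms: benzyl bromide, BrCc1ccccc1
Why: Williamson mono-etherification favours the unhindered hydroxyl para to bromine over the hydroxyl ortho to bromine, and the minor regioisomer and bis-ether are removed by chromatography.

**Step 11**
Reactants: 17 5-(benzyloxy)-2-bromophenol
Product: 18 4-(benzyloxy)-1-bromo-2-(methoxymethoxy)benzene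
Conditions: MOMCl (1.5 equiv), i-Pr2NEt (2 equiv), CH2Cl2, 0 °C → rt
Reagents that add atoms: chloromethyl methyl ether, COCCl
Why: Williamson-type MOM protection of the remaining phenol gives the second aryl bromide, with the acid-labile group at the oxygen that will become the pyranone oxygen and the benzyl group at the future 7-oxygen.

**Step 12**
Reactants: 15 (4S)-4-{bis[4-(benzyloxy)phenyl]methyl}-5-[4-methoxy-2-(methoxymethoxy)phenyl]oxolan-2-one; 18 4-(benzyloxy)-1-bromo-2-(methoxymethoxy)benzene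
Product: 20 (3S)-1-[4-(benzyloxy)-2-(methoxymethoxy)phenyl]-3-{bis[4-(benzyloxy)phenyl]methyl}-4-hydroxy-4-[4-methoxy-2-(methoxymethoxy)phenyl]butan-1-one (both C4 epimers), via aryllithium 19 (not isolated)
Conditions: 18 (1.3 equiv), n-BuLi (1.25 equiv), THF, −78 °C; then 15, −78 °C, 1 h; aq. NH4Cl, −78 °C → rt
Reagents that add atoms: none
Why: Aryllithium addition to the γ-lactone stops at the chelated tetrahedral lithium hemiketalate, which opens on work-up to the γ-hydroxy aryl ketone (ring–chain tautomer of the lactol), and the stereocentre is not involved.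

**Step 13**
Reactants: 20 (3S)-1-[4-(benzyloxy)-2-(methoxymethoxy)phenyl]-3-{bis[4-(benzyloxy)phenyl]methyl}-4-hydroxy-4-[4-methoxy-2-(methoxymethoxy)phenyl]butan-1-one
Product: 21 (2S)-4-[4-(benzyloxy)-2-(methoxymethoxy)phenyl]-2-{bis[4-(benzyloxy)phenyl]methyl}-1-[4-methoxy-2-(methoxymethoxy)phenyl]butane-1,4-dione
Conditions: Dess–Martin periodinane (1.5 equiv), NaHCO3 (5 equiv), CH2Cl2, 0 °C → rt
Reagents that add atoms: none
Why: Dess–Martin oxidation of the benzylic carbinol (both epimers converge) under NaHCO3 buffering gives the 1,4-diketone without epimerising the hindered tertiary centre that is now α to a carbonyl.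

**Step 14**
Reactants: 21 (2S)-4-[4-(benzyloxy)-2-(methoxymethoxy)phenyl]-2-{bis[4-(benzyloxy)phenyl]methyl}-1-[4-methoxy-2-(methoxymethoxy)phenyl]butane-1,4-dione
Product: 22 (2S)-4-[4-(benzyloxy)-2-hydroxyphenyl]-2-{bis[4-(benzyloxy)phenyl]methyl}-1-(2-hydroxy-4-methoxyphenyl)butane-1,4-dione
Conditions: HCl (1.25 M in MeOH), THF, rt
Reagents that add atoms: none
Why: Acid-catalysed acetal cleavage frees the two phenols ortho to the carbonyls at room temperature, which is too mild for enolisation of the hindered stereocentre or Paal–Knorr furan formation, while benzyl and methyl ethers stay.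

**Step 15**
Reactants: 22 (2S)-4-[4-(benzyloxy)-2-hydroxyphenyl]-2-{bis[4-(benzyloxy)phenyl]methyl}-1-(2-hydroxy-4-methoxyphenyl)butane-1,4-dione
Product: 24 7-(benzyloxy)-3-[(2R)-1,1-bis[4-(benzyloxy)phenyl]-3-(2-hydroxy-4-methoxyphenyl)-3-oxopropan-2-yl]-4H-chromen-4-one, via enaminone 23 (not isolated)
Conditions: Me2NCH(OMe)2 (5 equiv), toluene, 80 °C; then AcOH, rt
Reagents that add atoms: N,N-dimethylformamide dimethyl acetal, COC(OC)N(C)C
Why: Enaminone-based chromone annulation: the amide acetal condenses at the only enolisable methylene, the chelated 2-hydroxyl adds to the enaminone β-carbon and Me2NH is expelled on acidification to close the 4H-chromen-4-one, while the tertiary stereocentre cannot condense and its hydrogen-bonded 2-hydroxyaryl ketone disfavours enolisation.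

**Step 16**
Reactants: 24 7-(benzyloxy)-3-[(2R)-1,1-bis[4-(benzyloxy)phenyl]-3-(2-hydroxy-4-methoxyphenyl)-3-oxopropan-2-yl]-4H-chromen-4-one
Product: 25 7-hydroxy-3-[(2R)-3-(2-hydroxy-4-methoxyphenyl)-1,1-bis(4-hydroxyphenyl)-3-oxopropan-2-yl]-4H-chromen-4-one
Conditions: BCl3 (1 M in CH2Cl2, 8 equiv), C6HMe5 (10 equiv), CH2Cl2, −78 °C; then H2O
Reagents that add atoms: none
Why: Lewis-acid debenzylation with pentamethylbenzene as benzyl-cation scavenger cleaves the three aryl benzyl ethers at −78 °C under non-basic, non-reducing conditions, so the methyl ether, the chromone double bond and the base-labile stereocentre are untouched.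

**Compound list**
1 | 4,4'-dihydroxybenzophenone | O=C(c1ccc(O)cc1)c1ccc(O)cc1 | starting material
2 | bis[4-(benzyloxy)phenyl]methanone | O=C(c1ccc(OCc2ccccc2)cc1)c1ccc(OCc2ccccc2)cc1 | intermediate
3 | 1,1'-(2-methoxyethene-1,1-diyl)bis[4-(benzyloxy)benzene] | COC=C(c1ccc(OCc2ccccc2)cc1)c1ccc(OCc2ccccc2)cc1 | intermediate
4 | 2,2-bis[4-(benzyloxy)phenyl]acetaldehyde | O=CC(c1ccc(OCc2ccccc2)cc1)c1ccc(OCc2ccccc2)cc1 | intermediate
5 | (3E)-5,5-bis[4-(benzyloxy)phenyl]pent-3-en-2-one | CC(=O)/C=C/C(c1ccc(OCc2ccccc2)cc1)c1ccc(OCc2ccccc2)cc1 | intermediate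
6 | (2R,3E)-5,5-bis[4-(benzyloxy)phenyl]pent-3-en-2-ol | C[C@@H](O)/C=C/C(c1ccc(OCc2ccccc2)cc1)c1ccc(OCc2ccccc2)cc1 | intermediate
7 | ethyl (2R,3E)-5,5-bis[4-(benzyloxy)phenyl]pent-3-en-2-yl ketene acetal | C=C(OCC)O[C@H](C)/C=C/C(c1ccc(OCc2ccccc2)cc1)c1ccc(OCc2ccccc2)cc1 | intermediate
8 | ethyl (3R,4E)-3-{bis[4-(benzyloxy)phenyl]methyl}hex-4-enoate | CCOC(=O)C[C@H](/C=C/C)C(c1ccc(OCc2ccccc2)cc1)c1ccc(OCc2ccccc2)cc1 | intermediate
9 | ethyl (3S)-3-{bis[4-(benzyloxy)phenyl]methyl}-4,5-dihydroxyhexanoate (diol diastereomers) | CCOC(=O)C[C@H](C(O)C(C)O)C(c1ccc(OCc2ccccc2)cc1)c1ccc(OCc2ccccc2)cc1 | intermediate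
10 | ethyl (3S)-3-{bis[4-(benzyloxy)phenyl]methyl}-4-oxobutanoate | CCOC(=O)C[C@H](C=O)C(c1ccc(OCc2ccccc2)cc1)c1ccc(OCc2ccccc2)cc1 | intermediate
11 | 2-bromo-5-methoxyphenol | COc1ccc(Br)c(O)c1 | starting material
12 | 1-bromo-4-methoxy-2-(methoxymethoxy)benzene | COCOc1cc(OC)ccc1Br | intermediate
13 | [4-methoxy-2-(methoxymethoxy)phenyl]lithium | [Li]c1ccc(OC)cc1OCOC | intermediate
14 | lithium alkoxide of ethyl (3S)-3-{bis[4-(benzyloxy)phenyl]methyl}-4-hydroxy-4-[4-methoxy-2-(methoxymethoxy)phenyl]butanoate | CCOC(=O)C[C@H](C(O[Li])c1ccc(OC)cc1OCOC)C(c1ccc(OCc2ccccc2)cc1)c1ccc(OCc2ccccc2)cc1 | intermediate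
15 | (4S)-4-{bis[4-(benzyloxy)phenyl]methyl}-5-[4-methoxy-2-(methoxymethoxy)phenyl]oxolan-2-one (C5 epimers) | O=C1C[C@H](C(O1)c1ccc(OC)cc1OCOC)C(c1ccc(OCc2ccccc2)cc1)c1ccc(OCc2ccccc2)cc1 | intermediate
16 | 4-bromobenzene-1,3-diol | Oc1ccc(Br)c(O)c1 | starting material
17 | 5-(benzyloxy)-2-bromophenol | Oc1cc(OCc2ccccc2)ccc1Br | intermediate
18 | 4-(benzyloxy)-1-bromo-2-(methoxymethoxy)benzene | COCOc1cc(OCc2ccccc2)ccc1Br | intermediate
19 | [4-(benzyloxy)-2-(methoxymethoxy)phenyl]lithium | [Li]c1ccc(OCc2ccccc2)cc1OCOC | intermediate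
20 | (3S)-1-[4-(benzyloxy)-2-(methoxymethoxy)phenyl]-3-{bis[4-(benzyloxy)phenyl]methyl}-4-hydroxy-4-[4-methoxy-2-(methoxymethoxy)phenyl]butan-1-one (C4 epimers) | COCOc1cc(OCc2ccccc2)ccc1C(=O)C[C@H](C(O)c1ccc(OC)cc1OCOC)C(c1ccc(OCc2ccccc2)cc1)c1ccc(OCc2ccccc2)cc1 | intermediate
21 | (2S)-4-[4-(benzyloxy)-2-(methoxymethoxy)phenyl]-2-{bis[4-(benzyloxy)phenyl]methyl}-1-[4-methoxy-2-(methoxymethoxy)phenyl]butane-1,4-dione | COCOc1cc(OCc2ccccc2)ccc1C(=O)C[C@H](C(=O)c1ccc(OC)cc1OCOC)C(c1ccc(OCc2ccccc2)cc1)c1ccc(OCc2ccccc2)cc1 | intermediate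
22 | (2S)-4-[4-(benzyloxy)-2-hydroxyphenyl]-2-{bis[4-(benzyloxy)phenyl]methyl}-1-(2-hydroxy-4-methoxyphenyl)butane-1,4-dione | Oc1cc(OCc2ccccc2)ccc1C(=O)C[C@H](C(=O)c1ccc(OC)cc1O)C(c1ccc(OCc2ccccc2)cc1)c1ccc(OCc2ccccc2)cc1 | intermediate
23 | (2R)-4-[4-(benzyloxy)-2-hydroxyphenyl]-2-{bis[4-(benzyloxy)phenyl]methyl}-3-[(dimethylamino)methylidene]-1-(2-hydroxy-4-methoxyphenyl)butane-1,4-dione | CN(C)C=C(C(=O)c1ccc(OCc2ccccc2)cc1O)[C@H](C(=O)c1ccc(OC)cc1O)C(c1ccc(OCc2ccccc2)cc1)c1ccc(OCc2ccccc2)cc1 | intermediate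
24 | 7-(benzyloxy)-3-[(2R)-1,1-bis[4-(benzyloxy)phenyl]-3-(2-hydroxy-4-methoxyphenyl)-3-oxopropan-2-yl]-4H-chromen-4-one | COc1ccc(C(=O)[C@@H](c2coc3cc(OCc4ccccc4)ccc3c2=O)C(c2ccc(OCc3ccccc3)cc2)c2ccc(OCc3ccccc3)cc2)c(O)c1 | intermediate
25 | 7-hydroxy-3-[(2R)-3-(2-hydroxy-4-methoxyphenyl)-1,1-bis(4-hydroxyphenyl)-3-oxopropan-2-yl]-4H-chromen-4-one | COc1ccc(C(=O)[C@@H](c2coc3cc(O)ccc3c2=O)C(c2ccc(O)cc2)c2ccc(O)cc2)c(O)c1 | target

**Totals**
Total step count: 16. Longest linear sequence: 13 steps (steps 1–7, 9, 12–16).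

**Steps most likely to fail, with fallbacks**

Step 5 (the bulky, lipophilic enone may be a poor ketoreductase substrate). The fallback sets out from 5 and comes back at 6. Luche reduction (NaBH4, CeCl3·7H2O, MeOH, −20 °C) gives racemic (3E)-5,5-bis[4-(benzyloxy)phenyl]pent-3-en-2-ol F1. A dynamic kinetic resolution with a lipase (immobilised Candida antarctica lipase B), the racemisation catalyst (η5-C5Ph5)Ru(CO)2Cl with KOtBu, and isopropenyl acetate in toluene at rt acylates only the (R)-alcohol while the ruthenium complex keeps racemising the (S)-alcohol. This gives (2R,3E)-5,5-bis[4-(benzyloxy)phenyl]pent-3-en-2-yl acetate F2, and K2CO3 in MeOH then returns 6.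

Step 12 (double addition to the lactone or enolisation instead of addition). The fallback sets out from 15 and comes back at 20. i-PrMgCl with MeNH(OMe)·HCl in THF at −20 °C opens the lactone to the γ-hydroxy Weinreb amide (3S)-3-{bis[4-(benzyloxy)phenyl]methyl}-4-hydroxy-N-methoxy-4-[4-methoxy-2-(methoxymethoxy)phenyl]-N-methylbutanamide F3. This is treated at once with aryllithium 19 (2.3 equiv, THF, −78 °C); the chelated N-methoxy adduct cannot add a second aryl group and gives 20 on work-up.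

Step 15 (the methylene next to the crowded stereocentre may condense slowly, and the free phenols consume reagent). The fallback sets out from 21 and comes back at 24, leaving out step 14. The MOM-protected diketone is condensed with tert-butoxybis(dimethylamino)methane (toluene, 55 °C), which is more reactive than the dimethyl acetal and is not quenched because no phenol is free. This gives (2R)-4-[4-(benzyloxy)-2-(methoxymethoxy)phenyl]-2-{bis[4-(benzyloxy)phenyl]methyl}-3-[(dimethylamino)methylidene]-1-[4-methoxy-2-(methoxymethoxy)phenyl]butane-1,4-dione F4. HCl in MeOH/THF at rt then removes both MOM groups and closes the pyranone with loss of dimethylamine to give 24.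

**Further compounds**
F1 | step 5 | (3E)-5,5-bis[4-(benzyloxy)phenyl]pent-3-en-2-ol (racemate) | CC(O)/C=C/C(c1ccc(OCc2ccccc2)cc1)c1ccc(OCc2ccccc2)cc1
F2 | step 5 | (2R,3E)-5,5-bis[4-(benzyloxy)phenyl]pent-3-en-2-yl acetate | CC(=O)O[C@H](C)/C=C/C(c1ccc(OCc2ccccc2)cc1)c1ccc(OCc2ccccc2)cc1
F3 | step 12 | (3S)-3-{bis[4-(benzyloxy)phenyl]methyl}-4-hydroxy-N-methoxy-4-[4-methoxy-2-(methoxymethoxy)phenyl]-N-methylbutanamide | CON(C)C(=O)C[C@H](C(O)c1ccc(OC)cc1OCOC)C(c1ccc(OCc2ccccc2)cc1)c1ccc(OCc2ccccc2)cc1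
F4 | step 15 | (2R)-4-[4-(benzyloxy)-2-(methoxymethoxy)phenyl]-2-{bis[4-(benzyloxy)phenyl]methyl}-3-[(dimethylamino)methylidene]-1-[4-methoxy-2-(methoxymethoxy)phenyl]butane-1,4-dione | CN(C)C=C(C(=O)c1ccc(OCc2ccccc2)cc1OCOC)[C@H](C(=O)c1ccc(OC)cc1OCOC)C(c1ccc(OCc2ccccc2)cc1)c1ccc(OCc2ccccc2)cc1
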